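The readings were generated by integration with made-up constants; scatter was added.

A one-step world has a balance with no remainder: [starting material] + [target] equals the charge. I held the north-west run against that balance to reckon the new flask.

| flask | starting material | coupling partner | second substrate | precatalyst | remark | time |
|---|---|---|---|---|---|---|
| north-west | 1 M | 1.1 equiv | 1 equiv | 16 mol% | run made earlier |  |
| flask | 1.0 M | 1.10 equiv | 1.00 equiv | 7.8 mol% |  | 2.5 d |

north-west run (percent of the starting material charged)

| time / h | target / % | starting material / % |
|---|---|---|
| 3.00 | 25.3 | 75.0 |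
| 6.00 | 38.9 | 51.8 |
| 10.0 | 46.6 | 36.0 |
| 12.0 | 49.9 | 30.3 |
| 15.0 | 44.7 | 28.1 |
| 20.0 | 41.4 | 25.7 |

(scatter of a reading: 1 percentage point)

* the best time, 2.5 d at the latest, for target
* the amount of target, in percent of the starting material charged, at that time

1. In the north-west run, the remainder read 9.30% at 6.00 h and 32.9% at 20.0 h, while [target] averaged 44.3%. The remainder's rise per hour per unit of target was my leak constant, 0.0381 h⁻¹, a reading with the scatter of that run.

2. First rung: the early north-west fall of starting material, read as first order, gave 0.0959 h⁻¹, a half-life of 7.23 h.

3. Next rung: scaling by precatalyst, which is a guess, gave the flask 0.0467 h⁻¹, a half-life of 14.8 h.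

4. The leak came next, of like size though slower than that, with a half-life of 18.2 h.

5. Last rung: after 12.0 h, the north-west starting material fell at 0.0206 h⁻¹, a half-life of 33.6 h. I left this stall out.

6. In my reckoning, target peaked where its making equalled leak constant times [target]. For the flask, my two rates gave 40.6% at 0.986 d.

The forecast gave 37% (28% to 46%) at 0.6 d (0.35 d to 1.1 d), adding “After the peak, target only decays”.

The flask gave 42.9% at 0.590 d.

    starting material + coupling partner + catalyst → catalyst + target (k = 7.75 × 10⁻⁴ L² mol⁻² s⁻¹)
    second substrate + coupling partner + catalyst → catalyst + second product (k = 1.03 × 10⁻⁴ L² mol⁻² s⁻¹)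
    target ⇌ isomer of the product (K = 2.10, k = 1.56 × 10⁻⁵ s⁻¹)
    coupling partner + precatalyst → catalyst + spent reagent (k = 5.04 × 10⁻⁵ L mol⁻¹ s⁻¹)

In the flask, the remainder stood as the isomer of the product, 19.8% at the best time. From 0.250 d to 1.25 d it rose in the flask from 4.43% to 41.4%, by 37 percentage points. My leak constant, times target averaged over the states at 0.250 d, 0.590 d and 1.25 d, gave a rise of 33 points over that stretch. For the neighbouring flask at 20 mol% of precatalyst, the same reckoning gave 58.6%; that flask reached 49.1%.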